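**Plan**

1. Retrosynthetic cuts: the C8 ester (last step); C12–O6 and C6–C7 (one chromium-mediated closure gives the ten-membered carbocycle and the α-methylene lactone); O1–C3 of the furanone together with the C1 carbonyl (back to an oxirane O1–C10–C1 plus the alkyne C2≡C3); C1–C2 (Pd coupling); C9–C10 (enolate + epoxide).
2. Enabling feature: in the 3(2H)-furanone the ring oxygen O1 sits on quaternary C10, next to the C1 ketone, and also on C3. O1–C10–C1 can therefore pre-exist as an oxirane whose C1 is at the ketone (ketal) level, held as the epoxide of a 3,4-dihydro-2H-pyran that ties C1 to O7; the two missing ring atoms are the alkyne carbons C2 and C3 on C1.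
3. Forward order of rings: δ-lactone → cyclic ketene acetal phosphate → 6-alkynyl dihydropyran (temporary ring) → epoxy ether → 3→5 ring expansion to the furanone with release of the C7 hydroxyl → bromomethyl enoate / Z-enal → carbocycle and lactone together → C8 ester.
4. Stereochemistry: C8 is bought ((R)-trityl glycidyl ether). C10 is relayed from C8 in the epoxidation and carried unchanged through the ring expansion. C7 and C6 are relayed from C8 in the macrocyclisation. The 4Z alkene is bought; the side-chain 2E alkene comes from a thermodynamic allylic transposition.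

Key step: step 8

Remark: carbons carry the germacranolide numbers of the target throughout (C1 ketone, C2=C3, C4=C5, C6 lactone carbinol, C7, C8 ester carbinol, C9, C10 quaternary, C11–C13 methylene lactone, C14/C15 methyls; O1 = furanone ring oxygen, O6/O7/O8 = oxygens on C6/C7/C8).

**Step 1**
Reactants: 1 (2R)-2-[(triphenylmethoxy)methyl]oxirane ((R)-trityl glycidyl ether); 2 4-propanoylmorpholine
Product: 3 (4R)-4-hydroxy-2-methyl-1-(morpholin-4-yl)-5-(triphenylmethoxy)pentan-1-one (both C2 epimers)
Conditions: 2, LDA, LiCl, THF, −78 °C; then 1, −78 °C → rt; H2O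
Reagents that add atoms: none
Why: Lithium amide-enolate opening of a terminal epoxide (SN2 at the unsubstituted carbon, forming C9–C10) is a standard route to γ-hydroxy amides; the C8 stereocentre comes unchanged from the bought epoxide, and the C10 centre formed here is of no consequence because it becomes sp2 in step 4.

**Step 2**
Reactants: 3 (4R)-4-hydroxy-2-methyl-1-(morpholin-4-yl)-5-(triphenylmethoxy)pentan-1-one
Product: 4 (4R)-2-methyl-1-(morpholin-4-yl)-4-[(triisopropylsilyl)oxy]-5-(triphenylmethoxy)pentan-1-one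
Conditions: TIPSOTf, 2,6-lutidine, CH2Cl2, −78 → 0 °C
Reagents that add atoms: triisopropylsilyl triflate, CC(C)[Si](C(C)C)(C(C)C)OS(=O)(=O)C(F)(F)F
Why: Silylation of the secondary alcohol with a silyl triflate and a hindered base; the bulky, acid-stable TIPS ether is chosen to survive steps 3 and 12 and to screen one face of the ring in step 7.

**Step 3**
Reactants: 4 (4R)-2-methyl-1-(morpholin-4-yl)-4-[(triisopropylsilyl)oxy]-5-(triphenylmethoxy)pentan-1-one
Product: 6 (5R)-3-methyl-5-[(triisopropylsilyl)oxy]oxan-2-one (both C3 epimers), via δ-hydroxy amide 5 (not isolated)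
Conditions: p-TsOH·H2O (1.2 equiv), MeOH–CH2Cl2, rt; then PhMe, 70 °C
Reagents that add atoms: none
Why: Acid-catalysed detritylation (trityl cation trapped by methanol) frees the C7 hydroxyl, which on warming with stoichiometric sulfonic acid lactonises onto the morpholine amide (acid-promoted lactonisation of a δ-hydroxy amide, the amine leaving as its salt), giving the ring that later holds C1 and O7 together.

**Step 4**
Reactants: 6 (5R)-3-methyl-5-[(triisopropylsilyl)oxy]oxan-2-one
Product: 7 diphenyl (3R)-5-methyl-3-[(triisopropylsilyl)oxy]-3,4-dihydro-2H-pyran-6-yl phosphate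
Conditions: KHMDS, (PhO)2P(O)Cl, HMPA, THF, −78 °C
Reagents that add atoms: diphenyl chlorophosphate, O=P(Cl)(Oc1ccccc1)Oc1ccccc1
Why: Enolisation of the lactone and O-phosphorylation gives a cyclic ketene acetal phosphate (an established class of enol phosphates for cross-coupling), which erases the C10 centre and fixes the C1=C10 geometry within the six-membered ring.

**Step 5**
Reactants: 8 (2Z)-3-methylpent-2-en-4-yn-1-ol
Product: 9 tert-butyl(dimethyl){[(2Z)-3-methylpent-2-en-4-yn-1-yl]oxy}silane
Conditions: TBSCl, imidazole, DMF, 0 °C → rt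
Reagents that add atoms: tert-butyldimethylsilyl chloride, CC(C)(C)[Si](C)(C)Cl
Why: Routine silylation of the primary alcohol; a silyl ether is used at O6 because a free hydroxyl or an alkyl ether on a (Z)-enyne would itself attack the alkyne under gold catalysis in step 8.

**Step 6**
Reactants: 7 diphenyl (3R)-5-methyl-3-[(triisopropylsilyl)oxy]-3,4-dihydro-2H-pyran-6-yl phosphate; 9 tert-butyl(dimethyl){[(2Z)-3-methylpent-2-en-4-yn-1-yl]oxy}silane
Product: 10 tert-butyl(dimethyl){[(2Z)-3-methyl-5-{(3R)-5-methyl-3-[(triisopropylsilyl)oxy]-3,4-dihydro-2H-pyran-6-yl}pent-2-en-4-yn-1-yl]oxy}silane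
Conditions: Pd(PPh3)4 (5 mol %), CuI (10 mol %), Et3N, THF, rt → 45 °C
Reagents that add atoms: none
Why: Sonogashira coupling of the terminal alkyne with the enol phosphate (Pd/Cu cross-coupling of enol phosphates) forms the C1–C2 bond and gives the 6-alkynyl dihydropyran with the Z enyne geometry unchanged.

**Step 7**
Reactants: 10 tert-butyl(dimethyl){[(2Z)-3-methyl-5-{(3R)-5-methyl-3-[(triisopropylsilyl)oxy]-3,4-dihydro-2H-pyran-6-yl}pent-2-en-4-yn-1-yl]oxy}silane
Product: 11 (1R,4R,6R)-1-[(3Z)-5-{[tert-butyl(dimethyl)silyl]oxy}-3-methylpent-3-en-1-yn-1-yl]-6-methyl-4-[(triisopropylsilyl)oxy]-2,7-dioxabicyclo[4.1.0]heptane (epoxy ether; oxirane oxygen trans to the C8 silyloxy group; used crude)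
Conditions: DMDO (1.05 equiv, acetone), CH2Cl2, −78 °C; volatiles removed at ≤ 0 °C
Reagents that add atoms: dimethyldioxirane, CC1(C)OO1
Why: Dioxirane epoxidation of an electron-rich cyclic enol ether (the reaction that makes 1,2-anhydro sugars from glycals) is much faster than attack on the enyne alkene, and oxygen should be delivered to the face of C1=C10 opposite the C8 silyloxy group, which prefers the pseudoaxial position on the half-chair (no syn-axial hydrogen, gauche O–C–C–O) and lies over C10, so that C10 (and with it C1) is set relative to C8.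

**Step 8**
Reactants: 11 (1R,4R,6R)-1-[(3Z)-5-{[tert-butyl(dimethyl)silyl]oxy}-3-methylpent-3-en-1-yn-1-yl]-6-methyl-4-[(triisopropylsilyl)oxy]-2,7-dioxabicyclo[4.1.0]heptane
Product: 12 (2R)-5-[(2Z)-4-{[tert-butyl(dimethyl)silyl]oxy}but-2-en-2-yl]-2-[(2R)-3-hydroxy-2-[(triisopropylsilyl)oxy]propyl]-2-methylfuran-3(2H)-one
Conditions: Ph3PAuNTf2 (5 mol %), H2O (5 equiv), THF, −20 °C → rt
Reagents that add atoms: water, O
Why: Proposed new method: the strained epoxy ether ionises at the ketal carbon C1 (the C1–O1 bond breaks with help from the lone pair of the pyran oxygen O7), water intercepts the oxocarbenium ion and the hemiketal collapses to the C1 ketone with release of the C7 hydroxyl, and the oxygen still bound to C10 then adds to C3 of the gold-activated alkyne and protodeauration gives the furanone, so that the three-membered ring O1–C10–C1 has grown by C2 and C3. The closest known reaction types are the Au/Pt-catalysed, nucleophile-assisted cycloisomerisation of 2-alkynyl oxiranes to furans and the gold-catalysed cyclisation of α′-hydroxy ynones to 3(2H)-furanones; what is new is the alkoxy group on the oxirane carbon, which turns the usual aromatisation into ketone formation. The furanone ring closes by 5-endo-dig attack of oxygen on the alkyne (O1–C3 bond). No new stereocentre is formed: C10 keeps the configuration fixed in step 7 because its C–O1 bond is never broken, and C8 is untouched. The step needs opening of the oxirane at C1 and not at C10, which the acetal and propargylic character of C1 secures, and attack on C3 by the C10 oxygen and not by O7 or O6, which is secured because O7 would have to close an eight-membered ring and O6 is a bulky silyl ether; the quaternary C10 rules out aromatisation to a furan.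

**Step 9**
Reactants: 12 (2R)-5-[(2Z)-4-{[tert-butyl(dimethyl)silyl]oxy}but-2-en-2-yl]-2-[(2R)-3-hydroxy-2-[(triisopropylsilyl)oxy]propyl]-2-methylfuran-3(2H)-one
Product: 13 (2R)-3-{(2R)-5-[(2Z)-4-{[tert-butyl(dimethyl)silyl]oxy}but-2-en-2-yl]-2-methyl-3-oxo-2,3-dihydrofuran-2-yl}-2-[(triisopropylsilyl)oxy]propanal
Conditions: Dess–Martin periodinane, CH2Cl2, 0 °C → rt
Reagents that add atoms: none
Why: Dess–Martin oxidation of the primary alcohol gives the α-silyloxy aldehyde under non-basic conditions that should not epimerise C8.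

**Step 10**
Reactants: 13 (2R)-3-{(2R)-5-[(2Z)-4-{[tert-butyl(dimethyl)silyl]oxy}but-2-en-2-yl]-2-methyl-3-oxo-2,3-dihydrofuran-2-yl}-2-[(triisopropylsilyl)oxy]propanal
Product: 14 methyl (4R)-5-{(2R)-5-[(2Z)-4-{[tert-butyl(dimethyl)silyl]oxy}but-2-en-2-yl]-2-methyl-3-oxo-2,3-dihydrofuran-2-yl}-3-hydroxy-2-methylidene-4-[(triisopropylsilyl)oxy]pentanoate (both C3 epimers)
Conditions: methyl propiolate, DIBAL-H, NMO, THF, 0 °C; then 13, 0 °C → rt
Reagents that add atoms: methyl propiolate, C#CC(=O)OC
Why: Vinylalumination (hydroalumination of methyl propiolate to the α-aluminoacrylate, then 1,2-addition to the aldehyde) gives the Morita–Baylis–Hillman-type adduct without an amine nucleophile that could isomerise the 4Z alkene or epimerise C8; the new C7 carbinol is formed as a mixture and is removed in step 11.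

**Step 11**
Reactants: 14 methyl (4R)-5-{(2R)-5-[(2Z)-4-{[tert-butyl(dimethyl)silyl]oxy}but-2-en-2-yl]-2-methyl-3-oxo-2,3-dihydrofuran-2-yl}-3-hydroxy-2-methylidene-4-[(triisopropylsilyl)oxy]pentanoate
Product: 15 methyl (2Z,4R)-2-(bromomethyl)-5-{(2R)-5-[(2Z)-4-{[tert-butyl(dimethyl)silyl]oxy}but-2-en-2-yl]-2-methyl-3-oxo-2,3-dihydrofuran-2-yl}-4-[(triisopropylsilyl)oxy]pent-2-enoate
Conditions: NBS, Me2S (premixed), CH2Cl2, −20 → 0 °C
Reagents that add atoms: N-bromosuccinimide, O=C1CCC(=O)N1Br
Why: Corey–Kim-type bromination (bromodimethylsulfonium salt) of a Baylis–Hillman alcohol proceeds with allylic transposition (SN2′) to the thermodynamically favoured (Z)-2-(bromomethyl)enoate, which removes the C7 carbinol centre.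

**Step 12**
Reactants: 15 methyl (2Z,4R)-2-(bromomethyl)-5-{(2R)-5-[(2Z)-4-{[tert-butyl(dimethyl)silyl]oxy}but-2-en-2-yl]-2-methyl-3-oxo-2,3-dihydrofuran-2-yl}-4-[(triisopropylsilyl)oxy]pent-2-enoate
Product: 16 methyl (2Z,4R)-2-(bromomethyl)-5-{(2R)-5-[(2Z)-4-hydroxybut-2-en-2-yl]-2-methyl-3-oxo-2,3-dihydrofuran-2-yl}-4-[(triisopropylsilyl)oxy]pent-2-enoate
Conditions: CSA (0.2 equiv), MeOH–CH2Cl2, 0 °C
Reagents that add atoms: none
Why: Acid-catalysed methanolysis cleaves the unhindered primary allylic TBS ether far faster than the hindered secondary TIPS ether, and the non-basic medium leaves the allylic bromide intact.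

**Step 13**
Reactants: 16 methyl (2Z,4R)-2-(bromomethyl)-5-{(2R)-5-[(2Z)-4-hydroxybut-2-en-2-yl]-2-methyl-3-oxo-2,3-dihydrofuran-2-yl}-4-[(triisopropylsilyl)oxy]pent-2-enoate
Product: 17 methyl (2Z,4R)-2-(bromomethyl)-5-{(2R)-2-methyl-3-oxo-5-[(2Z)-4-oxobut-2-en-2-yl]-2,3-dihydrofuran-2-yl}-4-[(triisopropylsilyl)oxy]pent-2-enoate
Conditions: MnO2, CH2Cl2, rt
Reagents that add atoms: none
Why: Manganese dioxide oxidises the allylic alcohol to the enal under neutral heterogeneous conditions that should keep the Z geometry.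

**Step 14**
Reactants: 17 methyl (2Z,4R)-2-(bromomethyl)-5-{(2R)-2-methyl-3-oxo-5-[(2Z)-4-oxobut-2-en-2-yl]-2,3-dihydrofuran-2-yl}-4-[(triisopropylsilyl)oxy]pent-2-enoate
Product: 19 8-O-triisopropylsilyl ether of the tricyclic hydroxy lactone 20 (all stereocentres arranged as in 28), via hydroxy ester 18 (not isolated)
Conditions: CrCl2 (8 equiv), THF, rt, slow addition (final 2 mM); then PPTS (cat.), CH2Cl2
Reagents that add atoms: none
Why: Intramolecular Nozaki–Hiyama (chromium(II)-mediated) allylation closes the ten-membered ring by γ-attack of the allylchromium on the aldehyde and the resulting alkoxide lactonises onto the methyl ester; C7 is set by delivery of the tethered aldehyde to the face of the allyl unit anti to the C8 silyloxy group with H8 in the allyl plane (allylic 1,3-strain), and C6 by the closed chair transition state of allylchromium reagents, which favours the anti adduct and hence the 6,7-trans lactone.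

**Step 15**
Reactants: 19 8-O-triisopropylsilyl ether of 20
Product: 20 (6S,7S,8R,10R)-8-hydroxy-1-oxo-3,10-epoxygermacra-2,4(Z),11(13)-trien-12,6-olide (8-deacyl target)
Conditions: HF·pyridine, pyridine, THF, 0 °C → rt
Reagents that add atoms: none
Why: Fluoride-mediated desilylation with buffered HF·pyridine removes the secondary TIPS ether under conditions that the α-methylene lactone and the furanone tolerate.

**Step 16**
Reactants: 21 acetaldehyde; 22 tert-butyl acrylate
Product: 23 tert-butyl 3-hydroxy-2-methylidenebutanoate (racemic)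
Conditions: DABCO (0.5 equiv), neat, rt
Reagents that add atoms: none
Why: Morita–Baylis–Hillman reaction of acetaldehyde with the acrylate under amine catalysis; the carbinol centre formed is racemic and is removed in step 17.

**Step 17**
Reactants: 23 tert-butyl 3-hydroxy-2-methylidenebutanoate
Product: 25 tert-butyl (2E)-2-(acetoxymethyl)but-2-enoate, via allylic acetate 24 (not isolated)
Conditions: Ac2O, Et3N, DMAP (cat.), CH2Cl2, 0 °C; then DABCO (0.2 equiv), THF, 65 °C
Reagents that add atoms: acetic anhydride, CC(=O)OC(C)=O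
Why: Acetylation followed by amine-catalysed SN2′–SN2′ transposition of the Baylis–Hillman acetate gives the thermodynamically favoured primary allylic acetate with the methyl group trans to the ester (2E).

**Step 18**
Reactants: 25 tert-butyl (2E)-2-(acetoxymethyl)but-2-enoate
Product: 26 (2E)-2-(acetoxymethyl)but-2-enoic acid
Conditions: TFA, CH2Cl2, 0 °C → rt
Reagents that add atoms: none
Why: Acidolysis of the tert-butyl ester (loss of isobutene) frees the acid without touching the acetate or the alkene geometry.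

**Step 19**
Reactants: 20 (6S,7S,8R,10R)-8-hydroxy-1-oxo-3,10-epoxygermacra-2,4(Z),11(13)-trien-12,6-olide; 26 (2E)-2-(acetoxymethyl)but-2-enoic acid
Product: 28 CNP0176571.1 (8-O-[(2E)-2-(acetoxymethyl)but-2-enoyl] ester of 20), via mixed anhydride 27 (not isolated)
Conditions: 26, 2,4,6-trichlorobenzoyl chloride, Et3N, THF, rt; then 20, DMAP (cat.), PhMe, rt
Reagents that add atoms: none
Why: Yamaguchi esterification through the mixed anhydride acylates the hindered C8 hydroxyl under mild conditions; no stereocentre is touched and the target results.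

**Compound list**

1 | (2R)-2-[(triphenylmethoxy)methyl]oxirane | C1[C@@H](O1)COC(c2ccccc2)(c2ccccc2)c2ccccc2 | starting material
2 | 4-propanoylmorpholine | CCC(=O)N1CCOCC1 | starting material
3 | (4R)-4-hydroxy-2-methyl-1-(morpholin-4-yl)-5-(triphenylmethoxy)pentan-1-one (C2 epimers) | CC(C[C@@H](O)COC(c1ccccc1)(c1ccccc1)c1ccccc1)C(=O)N1CCOCC1 | intermediate
4 | (4R)-2-methyl-1-(morpholin-4-yl)-4-[(triisopropylsilyl)oxy]-5-(triphenylmethoxy)pentan-1-one | CC(C[C@@H](O[Si](C(C)C)(C(C)C)C(C)C)COC(c1ccccc1)(c1ccccc1)c1ccccc1)C(=O)N1CCOCC1 | intermediate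
5 | (4R)-5-hydroxy-2-methyl-1-(morpholin-4-yl)-4-[(triisopropylsilyl)oxy]pentan-1-one | CC(C[C@@H](O[Si](C(C)C)(C(C)C)C(C)C)CO)C(=O)N1CCOCC1 | intermediate (not isolated)
6 | (5R)-3-methyl-5-[(triisopropylsilyl)oxy]oxan-2-one (C3 epimers) | CC1C[C@@H](O[Si](C(C)C)(C(C)C)C(C)C)COC1=O | intermediate
7 | diphenyl (3R)-5-methyl-3-[(triisopropylsilyl)oxy]-3,4-dihydro-2H-pyran-6-yl phosphate | O=P(Oc1ccccc1)(Oc1ccccc1)OC1=C(C)C[C@@H](O[Si](C(C)C)(C(C)C)C(C)C)CO1 | intermediate
8 | (2Z)-3-methylpent-2-en-4-yn-1-ol | C#C/C(C)=C\CO | starting material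
9 | tert-butyl(dimethyl){[(2Z)-3-methylpent-2-en-4-yn-1-yl]oxy}silane | C#C/C(C)=C\CO[Si](C)(C)C(C)(C)C | intermediate
10 | tert-butyl(dimethyl){[(2Z)-3-methyl-5-{(3R)-5-methyl-3-[(triisopropylsilyl)oxy]-3,4-dihydro-2H-pyran-6-yl}pent-2-en-4-yn-1-yl]oxy}silane | CC1=C(C#C/C(C)=C\CO[Si](C)(C)C(C)(C)C)OC[C@H](O[Si](C(C)C)(C(C)C)C(C)C)C1 | intermediate
11 | (1R,4R,6R)-1-[(3Z)-5-{[tert-butyl(dimethyl)silyl]oxy}-3-methylpent-3-en-1-yn-1-yl]-6-methyl-4-[(triisopropylsilyl)oxy]-2,7-dioxabicyclo[4.1.0]heptane | C(#C/C(C)=C\CO[Si](C)(C)C(C)(C)C)[C@@]12O[C@]1(C)C[C@@H](O[Si](C(C)C)(C(C)C)C(C)C)CO2 | intermediate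
12 | (2R)-5-[(2Z)-4-{[tert-butyl(dimethyl)silyl]oxy}but-2-en-2-yl]-2-[(2R)-3-hydroxy-2-[(triisopropylsilyl)oxy]propyl]-2-methylfuran-3(2H)-one | OC[C@H](O[Si](C(C)C)(C(C)C)C(C)C)C[C@@]1(C)OC(/C(C)=C\CO[Si](C)(C)C(C)(C)C)=CC1=O | intermediate
13 | (2R)-3-{(2R)-5-[(2Z)-4-{[tert-butyl(dimethyl)silyl]oxy}but-2-en-2-yl]-2-methyl-3-oxo-2,3-dihydrofuran-2-yl}-2-[(triisopropylsilyl)oxy]propanal | O=C[C@H](O[Si](C(C)C)(C(C)C)C(C)C)C[C@@]1(C)OC(/C(C)=C\CO[Si](C)(C)C(C)(C)C)=CC1=O | intermediate
14 | methyl (4R)-5-{(2R)-5-[(2Z)-4-{[tert-butyl(dimethyl)silyl]oxy}but-2-en-2-yl]-2-methyl-3-oxo-2,3-dihydrofuran-2-yl}-3-hydroxy-2-methylidene-4-[(triisopropylsilyl)oxy]pentanoate (C3 epimers) | C=C(C(=O)OC)C(O)[C@H](O[Si](C(C)C)(C(C)C)C(C)C)C[C@@]1(C)OC(/C(C)=C\CO[Si](C)(C)C(C)(C)C)=CC1=O | intermediate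
15 | methyl (2Z,4R)-2-(bromomethyl)-5-{(2R)-5-[(2Z)-4-{[tert-butyl(dimethyl)silyl]oxy}but-2-en-2-yl]-2-methyl-3-oxo-2,3-dihydrofuran-2-yl}-4-[(triisopropylsilyl)oxy]pent-2-enoate | COC(=O)/C(CBr)=C/[C@H](O[Si](C(C)C)(C(C)C)C(C)C)C[C@@]1(C)OC(/C(C)=C\CO[Si](C)(C)C(C)(C)C)=CC1=O | intermediate
16 | methyl (2Z,4R)-2-(bromomethyl)-5-{(2R)-5-[(2Z)-4-hydroxybut-2-en-2-yl]-2-methyl-3-oxo-2,3-dihydrofuran-2-yl}-4-[(triisopropylsilyl)oxy]pent-2-enoate | COC(=O)/C(CBr)=C/[C@H](O[Si](C(C)C)(C(C)C)C(C)C)C[C@@]1(C)OC(/C(C)=C\CO)=CC1=O | intermediate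
17 | methyl (2Z,4R)-2-(bromomethyl)-5-{(2R)-2-methyl-3-oxo-5-[(2Z)-4-oxobut-2-en-2-yl]-2,3-dihydrofuran-2-yl}-4-[(triisopropylsilyl)oxy]pent-2-enoate | COC(=O)/C(CBr)=C/[C@H](O[Si](C(C)C)(C(C)C)C(C)C)C[C@@]1(C)OC(/C(C)=C\C=O)=CC1=O | intermediate
18 | ring-closed hydroxy ester: ten-membered carbocycle bridged by the furanone, free C6 hydroxyl, methyl 2-propenoate unit on C7, C8 OTIPS (stereocentres arranged as in 19) | C=C(C(=O)OC)[C@@H]1[C@@H](O)/C=C(/C)C2=CC(=O)[C@@](C)(C[C@H]1O[Si](C(C)C)(C(C)C)C(C)C)O2 | intermediate (not isolated)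
19 | 8-O-triisopropylsilyl ether of 20 (6,7-trans lactone; spatial arrangement at C6, C7, C8, C10 as in 28) | C=C1C(=O)O[C@H]2/C=C(/C)C3=CC(=O)[C@@](C)(C[C@@H](O[Si](C(C)C)(C(C)C)C(C)C)[C@H]12)O3 | intermediate
20 | (6S,7S,8R,10R)-8-hydroxy-1-oxo-3,10-epoxygermacra-2,4(Z),11(13)-trien-12,6-olide | C=C1C(=O)O[C@H]2/C=C(/C)C3=CC(=O)[C@@](C)(C[C@@H](O)[C@H]12)O3 | intermediate
21 | acetaldehyde | CC=O | starting material
22 | tert-butyl acrylate | C=CC(=O)OC(C)(C)C | starting material
23 | tert-butyl 3-hydroxy-2-methylidenebutanoate (racemic) | CC(O)C(=C)C(=O)OC(C)(C)C | intermediate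
24 | tert-butyl 3-acetoxy-2-methylidenebutanoate (racemic) | CC(OC(C)=O)C(=C)C(=O)OC(C)(C)C | intermediate (not isolated)
25 | tert-butyl (2E)-2-(acetoxymethyl)but-2-enoate | C/C=C(/C(=O)OC(C)(C)C)COC(C)=O | intermediate
26 | (2E)-2-(acetoxymethyl)but-2-enoic acid | C/C=C(/C(=O)O)COC(C)=O | intermediate
27 | (2E)-2-(acetoxymethyl)but-2-enoic 2,4,6-trichlorobenzoic anhydride | C/C=C(/C(=O)OC(=O)c1c(Cl)cc(Cl)cc1Cl)COC(C)=O | intermediate (not isolated)
28 | CNP0176571.1, (6S,7S,8R,10R)-8-[(2E)-2-(acetoxymethyl)but-2-enoyloxy]-1-oxo-3,10-epoxygermacra-2,4(Z),11(13)-trien-12,6-olide | C=C1C(=O)O[C@H]2/C=C(/C)C3=CC(=O)[C@@](C)(C[C@@H](OC(=O)/C(=C/C)COC(C)=O)[C@H]12)O3 | target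

**Step count and risks**

Total step count: 19. Longest linear sequence: 15 steps (steps 1–4, 6–15 and 19).

Steps most likely to fail:

Step 8 (Proposed new method). What may go wrong: the ionised epoxy ether may leak into a 1,2-alkyl shift of the α-ketol type instead of being captured by water, or the O6 silyl ether may be lost under the Lewis-acidic conditions so that the freed (Z)-allylic hydroxyl competes for the alkyne. Fallback with known chemistry: setting out from 11, the epoxy ether is hydrolysed on purpose (wet THF, PPTS cat., 0 °C) and the product isolated as (2Z,7R,9R)-1-{[tert-butyl(dimethyl)silyl]oxy}-7,10-dihydroxy-3,7-dimethyl-9-[(triisopropylsilyl)oxy]dec-2-en-4-yn-6-one F1. This α′-hydroxy ynone is then closed by the established amine-mediated (Et2NH, EtOH) or cationic gold(I) 5-endo-dig cyclisation of α′-hydroxy ynones to 3(2H)-furanones, and the route is rejoined at 12.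

Step 7. What may go wrong: poor facial selectivity, because the controlling C8 substituent is 1,3 to C10 and its shielding rests only on a conformational preference. Fallback (reagent control before the enyne is attached): setting out from 6, the lactone is enolised (LDA, THF, −78 °C) and hydroxylated with an enantiopure (camphorsulfonyl)oxaziridine chosen to match the required face, giving (3R,5R)-3-hydroxy-3-methyl-5-[(triisopropylsilyl)oxy]oxan-2-one F2, from which the C3 epimer can be removed at this simple stage. Addition of the lithium acetylide of 9 (excess) to F2 gives the hydroxy ynone F1 of the first fallback, which is cyclised as described there, and the route is rejoined at 12.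

Step 14. What may go wrong: ring closure through the diastereomeric transition state (syn adduct, cis-fused lactone), or oligomerisation instead of closure of the strained ring. Fallback (stereochemical correction in place of kinetic control): setting out from 17, the ring is closed under zinc-mediated Barbier conditions (Zn, THF–aq. NH4Cl, high dilution), which are syn-selective with (Z)-2-(bromomethyl)enoates, giving the 6-epimeric cis-fused lactone F3. Saponification (LiOH, THF–H2O, 0 °C) gives the hydroxy acid F4, and Mitsunobu lactonisation (PPh3, DIAD, THF) closes the lactone with inversion at C6, rejoining the route at 19.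

**Further compounds**

F1 | step 8 | (2Z,7R,9R)-1-{[tert-butyl(dimethyl)silyl]oxy}-7,10-dihydroxy-3,7-dimethyl-9-[(triisopropylsilyl)oxy]dec-2-en-4-yn-6-one | OC[C@H](O[Si](C(C)C)(C(C)C)C(C)C)C[C@@](C)(O)C(=O)C#C/C(C)=C\CO[Si](C)(C)C(C)(C)C
F2 | step 7 | (3R,5R)-3-hydroxy-3-methyl-5-[(triisopropylsilyl)oxy]oxan-2-one | C[C@@]1(O)C[C@@H](O[Si](C(C)C)(C(C)C)C(C)C)COC1=O
F3 | step 14 | 6-epimer of 19 (cis-fused lactone, C8 OTIPS) | C=C1C(=O)O[C@@H]2/C=C(/C)C3=CC(=O)[C@@](C)(C[C@@H](O[Si](C(C)C)(C(C)C)C(C)C)[C@H]12)O3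
F4 | step 14 | ring-opened hydroxy acid of F3 (free C6 hydroxyl, 2-propenoic acid unit on C7) | C=C(C(=O)O)[C@@H]1[C@H](O)/C=C(/C)C2=CC(=O)[C@@](C)(C[C@H]1O[Si](C(C)C)(C(C)C)C(C)C)O2
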